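**Plan**

- The retrosynthesis first cuts the two C–C bonds of the CH2 bridge (ring A C6–CH2 and CH2–ring B). This releases the prenylated ring A trione, formaldehyde and the ring B ketone 1-(2,4-dihydroxy-6-methoxyphenyl)butan-1-one.
- It then cuts the CH2–CH= bond inside the prenyl group on C4 of ring A. Ring A (C1 ketone, C2 butyryl, C3–O, quaternary C4, C5–O, C6–H) is unsymmetrical, and prenyl is a methyl group lengthened by a 2-methylprop-1-enyl unit. The gem-dimethyl trione (butyrylfilicinic acid) is therefore achiral with two enantiotopic methyl groups on C4, and the oxygen on C5 can steer palladium to one of them.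
- Forward, no ring is closed. Ring A is the carbocycle of phloroglucinol, C-butyrylated and then dearomatised by double C-methylation; the methyl C–H alkenylation follows. Ring B comes from 5-methoxyresorcinol by acylation, and formaldehyde joins the two halves last.
- The only stereocentre (C4, R) is created in the C–H alkenylation by the chiral amino acid ligand on palladium, which chooses between the enantiotopic methyl groups. Being quaternary, it cannot epimerise afterwards.

Key step: step 3

Assumption: the enolised triones are drawn and named as the 3,5-dihydroxycyclohexa-2,5-dien-1-one tautomer, to which the (R) descriptor refers, and the enantiomer of N-acetyl-tert-leucine favouring the methyl group that leads to (R) is to be chosen by trial.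

**Route**

Step 1
Reactants: 1 phloroglucinol; 2 butyryl chloride
Product: 3 butyrylphloroglucinol, 1-(2,4,6-trihydroxyphenyl)butan-1-one
Conditions: AlCl3 (3 equiv), PhNO2/CH2Cl2, 0 °C to 40 °C; then ice, 1 M HCl
Reagents that add atoms: none
Why: Friedel–Crafts C-acylation of the electron-rich triol, whose three ring positions are equivalent; the first acyl group, held as an aluminium chelate, deactivates the ring against a second acylation.

Step 2
Reactants: 3 butyrylphloroglucinol
Product: 5 butyrylfilicinic acid (2-butanoyl-3,5-dihydroxy-4,4-dimethylcyclohexa-2,5-dien-1-one), via monomethyl ketone 4 (not isolated)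
Conditions: NaOMe (4 equiv), MeI (2.2 equiv), MeOH, 0 °C to rt; then 1 M HCl; NaHCO3 extraction of the acidic trione, chromatography
Reagents that add atoms: iodomethane, CI
Why: Base-mediated C-methylation of the phloroglucinol phenolate in which the second methyl group enters at the already methylated carbon (alkylative dearomatisation), the classical entry to acylfilicinic acids; the strongly acidic trione 5 should be separable from phenolic congeners by bicarbonate extraction.

Step 3
Reactants: 5 butyrylfilicinic acid; 6 2-methylprop-1-enylboronic acid pinacol ester
Product: 7 (R)-2-butanoyl-3,5-dihydroxy-4-methyl-4-(3-methylbut-2-en-1-yl)cyclohexa-2,5-dien-1-one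
Conditions: Pd(OAc)2 (10 mol %), N-acetyl-tert-leucine (20 mol %) of the handedness required for (R)-7, 6 (2 equiv), Ag2CO3 (1.5 equiv), H2O (5 equiv), t-AmylOH, 80 °C, N2, stopped at partial conversion; then aq citric acid
Reagents that add atoms: none
Why: Proposed new method: the enolate oxygen on C5 of 5 (O5), the anionic end of a vinylogous carboxylate, should bind divalent palladium carrying the mono-N-protected amino acid, concerted metalation–deprotonation of one C4 methyl group (N-acetyl oxygen as internal base) should give a five-membered palladacycle (Pd, O, C5, C4, CH2), and transmetalation with 6 followed by C(sp3)–C(sp2) reductive elimination should form the CH2–CH= bond of the prenyl group before Ag2CO3 returns zerovalent palladium to the divalent state. The closest known reaction types are the enantioselective, carboxylate-directed desymmetrising β-C(sp3)–H cross-coupling of gem-dimethyl and small-ring carboxylic acids with organoboron reagents under amino acid ligands and the oxime-directed methyl C–H functionalisation of 2,2-dimethylcycloalkanones; an enolate oxygen of a cyclic trione has not served as the directing group. No ring is closed in the product, and the C4 stereocentre is set by the chiral ligand (catalyst control), which makes cleavage of one of the two enantiotopic methyl groups faster, so that the methyl group chosen fixes the configuration as R. The step needs direction from O5 and not from the oxygen on C3, which would pick the other methyl group; the C3 oxygen is held in the six-membered chelate with the butyryl carbonyl and is shielded by the acyl chain, whereas O5 is the free, most acidic oxygen with only C6–H beside it. It also needs the methyl C–H bond to react in preference to C6–H and to the product: a C6-bound palladium enolate is a doubly stabilised carbon ligand that is reluctant to undergo reductive elimination, the palladacycle carbon is neopentyl-type without β-hydrogen so β-hydride elimination is excluded, benzoquinone is left out because the dione carbon would add to it, and the run is stopped at partial conversion so that the more hindered remaining methyl group of 7 is not alkenylated.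

Step 4
Reactants: 8 5-methoxyresorcinol; 2 butyryl chloride
Product: 9 desaspidinol, 1-(2,4-dihydroxy-6-methoxyphenyl)butan-1-one
Conditions: AlCl3 (2.2 equiv), PhNO2/CH2Cl2, 0 °C to rt; then ice, 1 M HCl; chromatography
Reagents that add atoms: none
Why: Friedel–Crafts acylation in which two of the three activated ring positions (each between OH and OMe) lead to 9 and only one (between the two OH groups) to the symmetrical 2,6-dihydroxy-4-methoxy isomer, which differs in polarity and should be removed by chromatography; the low temperature guards the methyl ether against cleavage by AlCl3.

Step 5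
Reactants: 7 (R)-prenyl trione; 9 desaspidinol
Product: 11 (R)-2-butanoyl-6-[(3-butanoyl-2,6-dihydroxy-4-methoxyphenyl)methyl]-3,5-dihydroxy-4-methyl-4-(3-methylbut-2-en-1-yl)cyclohexa-2,5-dien-1-one (the target), via hydroxymethyl trione 10 (not isolated)
Conditions: 9 (3 equiv), 37% aq HCHO (1.1 equiv), 1% aq KOH, 0 °C, N2, short reaction time; then 1 M HCl; chromatography
Reagents that add atoms: formaldehyde, C=O
Why: Base-mediated hydroxymethylation of the C6 enolate carbon of 7, loss of water to the 6-methylene trione and Michael-type addition of the phenolate of 9 through C3 (the carbon between its two hydroxyl groups and para to OMe), the classical formaldehyde coupling for methylene-bridged acylfilicinic acid/acylphloroglucinol dimers; the excess of 9 should suppress the symmetrical ring A dimer, and the quaternary C4 centre is untouched.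

**Compound list**

1 | phloroglucinol (benzene-1,3,5-triol) | Oc1cc(O)cc(O)c1 | starting material
2 | butyryl chloride (butanoyl chloride) | CCCC(Cl)=O | starting material
3 | butyrylphloroglucinol, 1-(2,4,6-trihydroxyphenyl)butan-1-one | CCCC(=O)c1c(O)cc(O)cc1O | intermediate
4 | 1-(2,4,6-trihydroxy-3-methylphenyl)butan-1-one (forms in the flask in step 2) | CCCC(=O)c1c(O)cc(O)c(C)c1O | intermediate
5 | butyrylfilicinic acid, 2-butanoyl-3,5-dihydroxy-4,4-dimethylcyclohexa-2,5-dien-1-one (achiral) | CCCC(=O)C1=C(O)C(C)(C)C(O)=CC1=O | intermediate
6 | 2-methylprop-1-enylboronic acid pinacol ester | CC(C)=CB1OC(C)(C)C(C)(C)O1 | starting material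
7 | (R)-2-butanoyl-3,5-dihydroxy-4-methyl-4-(3-methylbut-2-en-1-yl)cyclohexa-2,5-dien-1-one | CCCC(=O)C1=C(O)[C@](C)(CC=C(C)C)C(O)=CC1=O | intermediate
8 | 5-methoxyresorcinol (5-methoxybenzene-1,3-diol) | COc1cc(O)cc(O)c1 | starting material
9 | desaspidinol, 1-(2,4-dihydroxy-6-methoxyphenyl)butan-1-one | CCCC(=O)c1c(O)cc(O)cc1OC | intermediate
10 | (R)-2-butanoyl-3,5-dihydroxy-6-(hydroxymethyl)-4-methyl-4-(3-methylbut-2-en-1-yl)cyclohexa-2,5-dien-1-one (forms in the flask in step 5) | CCCC(=O)C1=C(O)[C@](C)(CC=C(C)C)C(O)=C(CO)C1=O | intermediate
11 | (R)-2-butanoyl-6-[(3-butanoyl-2,6-dihydroxy-4-methoxyphenyl)methyl]-3,5-dihydroxy-4-methyl-4-(3-methylbut-2-en-1-yl)cyclohexa-2,5-dien-1-one | CCCC(=O)C1=C(O)[C@](C)(CC=C(C)C)C(O)=C(Cc2c(O)cc(OC)c(C(=O)CCC)c2O)C1=O | target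

**Step count and risks**

Total step count: 5 steps. Longest linear sequence: 4 steps (steps 1, 2, 3 and 5 from phloroglucinol); step 4 is a one-step side branch to the ring B ketone.

Steps most likely to fail:

1. Step 3 (key step, new method).
   - Palladium may be bound by the acyl-dione unit as an O,O-chelate, which would stall turnover.
   - C–H cleavage may be steered from the C3 oxygen, which would lower the enantiomeric purity.
   - Silver- or palladium-mediated oxidation and alkenylation may occur at the enol carbon C6.
   - The new prenyl group may undergo Wacker-type oxidative cyclisation onto a neighbouring enol oxygen.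
   - A second alkenylation may take place at the remaining methyl group.
   - Fallback with known chemistry, setting out from 3 and coming back at 7: C-methylation of 3 with one equivalent of MeI (NaOMe, MeOH, 0 °C) would give 4, this time isolated. Alkylative dearomatisation of 4 with prenyl bromide (NaOMe, MeOH, 0 °C) at the methyl-bearing ring carbon would give racemic 2-butanoyl-3,5-dihydroxy-4-methyl-4-(3-methylbut-2-en-1-yl)cyclohexa-2,5-dien-1-one F1, separable from the aromatic C-prenyl isomer through its higher acidity. Preparative chromatography on a chiral stationary phase would then deliver 7 and leave the (S)-enantiomer F2.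

2. Step 5.
   - The methylene unit may exchange between partners under base (retro-Michael and re-addition), leading to the two symmetrical dimers.
   - 9 may attack through C5 instead of C3.
   - 9 may be alkylated twice.
   - Fallback setting out from 9 and coming back at 11: a Mannich reaction of 9 with aqueous dimethylamine and formaldehyde (EtOH, rt) would give 1-[3-[(dimethylamino)methyl]-2,4-dihydroxy-6-methoxyphenyl]butan-1-one F3, whose constitution can be secured before the chiral half is committed. Heating F3 with 7 (dioxane, 90 °C) should expel dimethylamine to form the ortho-quinone methide of ring B, which the enol carbon C6 of 7, the only nucleophilic carbon of that partner, should trap by conjugate addition to give 11.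

3. Step 2.
   - Methylation may stop at 4.
   - The second methyl group may enter at the free ring carbon (aromatic 3,5-dimethyl isomer).
   - A third C-methylation may occur at C6 of 5.
   - O-methylation may compete.
   - Fallback setting out from 1 and coming back at 5: diacetylation of 1 (Ac2O, BF3·OEt2) would give 2,4-diacetylphloroglucinol F4, in which both other ring carbons are blocked so that MeI/NaOMe can only install the geminal pair, giving diacetylfilicinic acid F5. Deacetylation in 80% aq H2SO4 at 80 °C would give filicinic acid F6, and Friedel–Crafts mono-acylation of F6 with 2 (AlCl3, PhNO2) would give 5.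

Further compounds
F1 | step 3 | racemic 2-butanoyl-3,5-dihydroxy-4-methyl-4-(3-methylbut-2-en-1-yl)cyclohexa-2,5-dien-1-one | CCCC(=O)C1=C(O)C(C)(CC=C(C)C)C(O)=CC1=O
F2 | step 3 | (S)-2-butanoyl-3,5-dihydroxy-4-methyl-4-(3-methylbut-2-en-1-yl)cyclohexa-2,5-dien-1-one | CCCC(=O)C1=C(O)[C@@](C)(CC=C(C)C)C(O)=CC1=O
F3 | step 5 | 1-[3-[(dimethylamino)methyl]-2,4-dihydroxy-6-methoxyphenyl]butan-1-one | CCCC(=O)c1c(O)c(CN(C)C)c(O)cc1OC
F4 | step 2 | 2,4-diacetylphloroglucinol, 1,1'-(2,4,6-trihydroxy-1,3-phenylene)diethanone | CC(=O)c1c(O)cc(O)c(C(C)=O)c1O
F5 | step 2 | diacetylfilicinic acid, 2,6-diacetyl-3,5-dihydroxy-4,4-dimethylcyclohexa-2,5-dien-1-one | CC(=O)C1=C(O)C(C)(C)C(O)=C(C(C)=O)C1=O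
F6 | step 2 | filicinic acid, 3,5-dihydroxy-4,4-dimethylcyclohexa-2,5-dien-1-one | CC1(C)C(O)=CC(=O)C=C1O
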